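The readings were generated by integration for an exercise.

The meeting opened on one question: does the vessel change how much of the X that reacts leaves as Q?

| flask | X | D | remark | time |
|---|---|---|---|---|
| ochre | 0.40 M | 1.1 equiv | run made earlier |  |
| blue | 0.20 M | 1.1 equiv | run made earlier |  |
| grey | 0.30 M | 1.1 equiv | run made earlier |  |
| green | 0.40 M | 2.2 equiv | run made earlier |  |
| maple | 0.40 M | 1.10 equiv | one stirred flow tank at steady state, fed with the mixture as stated, mean residence time 8.0 min |  |
| alder | 0.40 M | 1.10 equiv (fed, over 6.40 min) | a stirred flask in which D is dosed at a steady rate over 6.40 min without added volume, worked up at 8.0 min | 8.0 min |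
| cedar | 0.40 M | 1.10 equiv | everything together in a closed stirred flask, run for 8.0 min | 8.0 min |
| birch | 0.40 M | 1.10 equiv | one stirred flow tank at steady state, fed with the mixture as stated, mean residence time 24.0 min |  |

| run | time / min | Q / % | G / % | J / % |
|---|---|---|---|---|
| ochre | 2.00 | 18.1 | 9.4 | 64.2 |
| ochre | 4.00 | 19.1 | 9.8 | 66.9 |
| ochre | 6.00 | 20.2 | 10.5 | 69.2 |
| ochre | 8.00 | 19.2 | 10.5 | 68.5 |
| blue | 1.50 | 16.5 | 7.4 | 56.8 |
| blue | 3.00 | 18.2 | 9.3 | 61.6 |
| blue | 5.00 | 18.7 | 8.9 | 65.9 |
| blue | 6.00 | 18.6 | 9.4 | 66.9 |
| grey | 0.500 | 12.7 | 6.5 | 47.2 |
| grey | 1.33 | 17.1 | 9.2 | 58.4 |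
| grey | 3.00 | 17.4 | 9.3 | 64.9 |
| grey | 6.00 | 19.8 | 10.3 | 68.1 |
| green | 0.833 | 20.2 | 10.1 | 69.1 |
| green | 2.50 | 19.8 | 9.8 | 70.1 |
| green | 4.00 | 20.2 | 9.9 | 70.3 |
| green | 6.00 | 19.5 | 10.1 | 70.3 |

(readings scatter by 0.5 percentage points)

* the set-up with the highest share of Q in all that became Q or G or J, at the outlet or at the end ("none" if the first two lie within 2 percentage points) (maple / alder / cedar / birch / none)
* share of Q in all that became Q or G or J, at the outlet or at the end, maple
* share of Q in all that became Q or G or J, at the outlet or at the end, alder
* share of Q in all that became Q or G or J, at the outlet or at the end, cedar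
* share of Q in all that became Q or G or J, at the outlet or at the end, birch

- the stated concentrations are those of everything mixed, before any reaction; amounts are the same in each set-up
- the feed brings no volume worth counting
- the earlier runs were made in a closed, stirred flask
- a reading or a percentage of Q counts all its forms, free or not

The chair proposed following a single molecule of X: it meets D, and at that fork it goes to Q, G or J. The analyst summed the last readings of the earlier runs and got 19.7%, the fork share: the chance that a molecule of X which has reacted left as Q, usually called the selectivity for Q. She reported that the last reading of the blue run, at 0.20 M of X, gave 19.6%, and that of the green run, at 2.2 equiv of D, 19.5%. The grey run gave 19.1% as early as 0.500 min, each reading carrying 0.5 percentage points.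

One member objected. The earlier runs were closed flasks, and alder feeds D slowly. The analyst answered that a share holding still while X and D both change points to forks with the same partners, so their ratio should not follow the concentrations.

My own reckoning, as minute-taker, was the fork share, unchanged, in each set-up. The forecast, entered next, gave 20% for maple, 20% for alder, 20% for cedar, 20% for birch and none as best, holding that “Mixing pattern should therefore not matter”. That is the same verdict in a rounder figure.

The flask gives 19.8% in maple, 19.8% in alder, 19.8% in cedar and 19.8% in birch, so the best is none. The set-ups still differ in how far X goes: the maple tank held 14.1% of its X unreacted, against 1.1% in cedar at 8.00 min, and Q in maple, with its bound form E counted in, stood at 17.0% of the charge. The fork share applied to the reacted part of maple gives 16.9%.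

    X + D → J (k = 8.80 M⁻¹ min⁻¹)
    D + Q ⇌ E, settled at all times (K = 19.0 M⁻¹)
    X + D → Q (k = 2.50 M⁻¹ min⁻¹)
    X + D → G (k = 1.30 M⁻¹ min⁻¹)

A neighbour of alder, dosed the same way but with 0.280 equiv of D, ended with 72% of its X unreacted, so the fork share gives 5.52% of the charge as Q. The computed flask holds 5.55%, a share of 19.8%.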